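At early times the starting complex feeds the complex with one exchanged, and that complex in turn is used up, so its amount rises and falls.

| flask | starting complex | incoming ligand | remark | time |
|---|---|---|---|---|
| Wednesday's | 0.080 M | 1.8 equiv | run made earlier |  |
| Monday's | 0.32 M | 1.8 equiv | run made earlier |  |
| flask | 0.16 M | 1.80 equiv |  | 1.0 h |

| run | time / min | complex with one exchanged / % | complex with two exchanged / % |
|---|---|---|---|
| Wednesday's | 0.500 | 3.6 | 0.3 |
| Wednesday's | 1.33 | 6.8 | 0 |
| Wednesday's | 3.00 | 5.8 | 6.8 |
| Wednesday's | 8.00 | 2.8 | 13.8 |
| Wednesday's | 20.0 | 0.6 | 20.3 |
| Wednesday's | 50.0 | 0.1 | 23.1 |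
| Monday's | 0.500 | 11.9 | 6.6 |
| Monday's | 1.33 | 6.1 | 18.9 |
| Monday's | 3.00 | 5.1 | 33.0 |
| Monday's | 8.00 | 2.1 | 45.5 |
| Monday's | 20.0 | 0 | 48.1 |
| Monday's | 50.0 | 0 | 47.7 |

(standard deviation of a reading: 1 percentage point)

- what was read earlier has a scatter of 1 percentage point, one standard deviation

- the moment within 1.0 h at which there is most complex with one exchanged, in min
- the amount of complex with one exchanged, in percent of the starting complex charged, at that time

The two runs level off at 23.1% and 47.7% of the complex with two exchanged, while the complex with one exchanged has dropped to 0.1% and 0%. I read this as a second way out of that complex, one that needs no incoming ligand. I therefore hold the incoming ligand against an even-split concentration, which I reckon next. Wednesday's mean incoming ligand, taken midway between charge and remainder, is 0.0948 M. With Monday's 0.340 M, the plateaus give 0.315 M and 0.372 M. I take 0.344 M, the even-split concentration: the incoming ligand at which that complex goes equally both ways, a selectivity factor in concentration units.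

On the fastest rung, the complex with one exchanged peaks. I take the peak time to scale as one over the even-split concentration plus charged ligand, and the height as ligand over that sum. Wednesday's highest reading then gives about 1.03 min for this flask, and heights of 10.5% from Wednesday and 8.66% from Monday. On the slower rung, the starting complex drains over tens of minutes, and I expect this flask to end near 34.3% with two exchanged.

The forecast gives 0.9 min (0.6 min to 1.3 min) and 9.5% (7.5% to 11.5%), holding that “the rate scales with concentration”. My time is later.

The flask gives 8.44% at 1.12 min.

    starting complex + incoming ligand → leaving ligand + complex with one exchanged (k = 0.0141 L mol⁻¹ s⁻¹)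
    complex with one exchanged + incoming ligand → leaving ligand + complex with two exchanged (k = 0.0585 L mol⁻¹ s⁻¹)
    complex with one exchanged → decomposed reagent (k = 0.0173 s⁻¹)
    incoming ligand → decomposition product (k = 1.10 × 10⁻⁵ s⁻¹)

That time is later than mine, and the height lies below both of mine. The neighbouring flask has 0.64 M of starting complex, so its charged ligand is 1.15 M, above the even-split concentration 0.344 M. Scaling from Monday's first reading gives a height of 14.6%, and the neighbour reaches 12.5%. With Monday's mean equivalents, the final share comes to 66.4%, and after 1.00 h the neighbour holds 61.4% of complex with two exchanged.

The runs stem from a simulated flask with made-up constants; noise was put on by code.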